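**Plan**

- Retrosynthesis first cuts the cinnamate at its Cα=Cβ bond (Horner–Wadsworth–Emmons) and at the C6–O acyl bond, then takes the C4–O and C15–O bonds back to a C4=C15 methylene and a C4 ketone, so the cinnamate alkene is made only after osmylation.
- The decalin is cut at C5–C10 and C8–C9. Ring B (C5–C10) has oxygen on C6 beside the isopropyl-bearing C7, so at the silyl enol ether level it is a cyclohexene with C6=C7, the retron of a [4+2] between a C5=C6(OSi)–C7=C8 diene and a C9=C10 dienophile. C10 (bearing C14) is the dienophile β-carbon, the C1–C4 chain (C4 as ketal) is the tether that becomes ring A, and a carboxyl on C9, excised later, carries a chiral oxazolidinone.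
- The open chain is cut at C10–C1 (carbocupration of methyl but-2-ynoate, which fixes the E dienophile), at C4–C5 (acetamide enolate aldol) and at C6–C7 (alkenyl Grignard on an N-methoxy-N-methyl amide).
- Forward, the chain is joined C10–C1, then C4–C5, then C6–C7; auxiliary and silyl dienol ether are installed; rings A and B close together in one intramolecular Diels–Alder step; then C9 is decarboxylated, C6 reduced, C4 methylenated and dihydroxylated, and the ester olefinated.
- Stereochemistry: C10 from the (S)-4-benzyl oxazolidinone (face selection on the aluminium chelate), C5 from the endo transition state (trans fusion), C7 from axial protonation of the enol, C6 from equatorial hydride delivery, C4 from α-face osmylation, and the cinnamate E geometry from the olefination.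

Key step: step 10

Remark: eudesmane numbering is used throughout (ring A = C10, C1–C5; ring B = C5–C10; C14 = methyl on C10; C15 = carbon on C4; β = the face of C14). All ring-fused intermediates carry 5α-H and 10β-CH3, and from the C6 ketone onward 7α-H (7β-isopropyl). All starting materials are assumed to be purchasable.

**Route**

Step 1
Reactants: 1 2-(3-chloropropyl)-1,3-dioxolane; 2 methyl but-2-ynoate
Product: 5 methyl (E)-6-(1,3-dioxolan-2-yl)-3-methylhex-2-enoate, via Grignard reagent 3 (not isolated), via alkylcopper 4 (not isolated)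
Conditions: Mg, THF, 45 °C; CuBr·SMe2, THF/Me2S, −45 °C; 2, −78 °C; MeOH, −78 °C
Reagents that add atoms: none
Why: The alkylcopper adds syn across the ynoate at −78 °C and the alkenylcopper is protonated with retention (carbocupration of a 2-alkynoate), which places the new chain trans to the ester and fixes the E geometry of the later dienophile.

Step 2
Reactants: 5 methyl (E)-6-(1,3-dioxolan-2-yl)-3-methylhex-2-enoate
Product: 6 methyl (E)-3-methyl-7-oxohept-2-enoate
Conditions: 1 M HCl, THF, rt
Reagents that add atoms: water, O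
Why: Aqueous acid hydrolyses the aldehyde acetal (acetal hydrolysis) and leaves the conjugated ester untouched.

Step 3
Reactants: 6 methyl (E)-3-methyl-7-oxohept-2-enoate; 7 N-methoxy-N-methylacetamide
Product: 9 methyl (E)-7-hydroxy-9-[methoxy(methyl)amino]-3-methyl-9-oxonon-2-enoate (racemic), via lithium enolate 8 (not isolated)
Conditions: LiN(i-Pr)2, THF, −78 °C; then 6, −78 °C; AcOH quench
Reagents that add atoms: none
Why: The amide enolate adds to the aldehyde far faster than to the hindered β,β-disubstituted enoate (aldol addition), which brings in C5 and C6 with C6 already at the acyl level; the new carbinol centre at C4 is racemic and is erased in the next step.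

Step 4
Reactants: 9 methyl (E)-7-hydroxy-9-[methoxy(methyl)amino]-3-methyl-9-oxonon-2-enoate
Product: 10 methyl (E)-9-[methoxy(methyl)amino]-3-methyl-7,9-dioxonon-2-enoate
Conditions: Dess–Martin periodinane, CH2Cl2, rt
Reagents that add atoms: none
Why: Dess–Martin oxidation converts the secondary alcohol into the C4 ketone under neutral conditions that spare the enoate and the N-methoxy amide.

Step 5
Reactants: 10 methyl (E)-9-[methoxy(methyl)amino]-3-methyl-7,9-dioxonon-2-enoate
Product: 11 methyl (E)-6-[2-(2-{methoxy(methyl)amino}-2-oxoethyl)-1,3-dioxolan-2-yl]-3-methylhex-2-enoate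
Conditions: ethylene glycol, p-TsOH (cat.), benzene, reflux, Dean–Stark trap
Reagents that add atoms: ethylene glycol, OCCO
Why: Acid-catalysed ketalisation with azeotropic removal of water masks the C4 ketone as an achiral dioxolane, which removes the 1,3-dicarbonyl acidity before the organometallic step and keeps C4 from becoming part of the later enol system.

Step 6
Reactants: 11 methyl (E)-6-[2-(2-{methoxy(methyl)amino}-2-oxoethyl)-1,3-dioxolan-2-yl]-3-methylhex-2-enoate
Product: 12 (E)-6-[2-(2-{methoxy(methyl)amino}-2-oxoethyl)-1,3-dioxolan-2-yl]-3-methylhex-2-enoic acid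
Conditions: LiOH, THF/MeOH/H2O, 45 °C; then 1 M HCl to pH 3, 0 °C
Reagents that add atoms: lithium hydroxide (LiOH), [Li+].[OH-]
Why: Saponification cleaves the methyl ester while the amide and the ketal are inert to hydroxide, so the two carbonyl termini become different in kind.

Step 7
Reactants: 12 (E)-6-[2-(2-{methoxy(methyl)amino}-2-oxoethyl)-1,3-dioxolan-2-yl]-3-methylhex-2-enoic acid; 13 2-bromo-3-methylbut-1-ene
Product: 15 (E)-3-methyl-6-[2-(4-methyl-3-methylidene-2-oxopentyl)-1,3-dioxolan-2-yl]hex-2-enoic acid, via alkenylmagnesium bromide 14 (not isolated)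
Conditions: 13, Mg, THF (2.4 equiv of 14); 12, THF, −20 to 0 °C; inverse quench into cold 1 M HCl
Reagents that add atoms: none
Why: The first equivalent of Grignard reagent turns the acid into an unreactive magnesium carboxylate and the next adds to the N-methoxy-N-methyl amide to give a chelated tetrahedral adduct that releases the enone only on quenching (Weinreb ketone synthesis), forming C6–C7.

Step 8
Reactants: 15 (E)-3-methyl-6-[2-(4-methyl-3-methylidene-2-oxopentyl)-1,3-dioxolan-2-yl]hex-2-enoic acid; 16 (S)-4-benzyl-2-oxazolidinone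
Product: 18 (S)-4-benzyl-3-{(E)-3-methyl-6-[2-(4-methyl-3-methylidene-2-oxopentyl)-1,3-dioxolan-2-yl]hex-2-enoyl}oxazolidin-2-one, via mixed pivalic anhydride 17 (not isolated)
Conditions: t-BuCOCl, Et3N, THF, −20 °C; then 16, LiCl, rt
Reagents that add atoms: none
Why: The oxazolidinone nitrogen, activated by LiCl and Et3N, attacks the mixed anhydride at the less hindered enoyl carbonyl (mixed-anhydride N-acylation) under conditions mild enough for the enone and the ketal.

Step 9
Reactants: 18 (S)-4-benzyl-3-{(E)-3-methyl-6-[2-(4-methyl-3-methylidene-2-oxopentyl)-1,3-dioxolan-2-yl]hex-2-enoyl}oxazolidin-2-one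
Product: 19 (S)-4-benzyl-3-[(E)-6-{2-[(Z)-2-(tert-butyldimethylsilyloxy)-4-methyl-3-methylidenepent-1-en-1-yl]-1,3-dioxolan-2-yl}-3-methylhex-2-enoyl]oxazolidin-2-one
Conditions: TBSOTf, Et3N, CH2Cl2, −78 to 0 °C; isolation on Et3N-deactivated silica
Reagents that add atoms: tert-butyldimethylsilyl triflate (TBSOTf), CC(C)(C)[Si](C)(C)OS(=O)(=O)C(F)(F)F
Why: Soft enolisation with silyl triflate and amine occurs at the more Lewis-basic ketone and not at the imide, C5 is the only enolisable position, and the Z enol ether is favoured because the bulky C4 avoids the branched C7 (silyl enol ether formation), which gives the cross-conjugated 2-silyloxydiene with the tether on the outside of the diene terminus.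

Step 10
Reactants: 19 (S)-4-benzyl-3-[(E)-6-{2-[(Z)-2-(tert-butyldimethylsilyloxy)-4-methyl-3-methylidenepent-1-en-1-yl]-1,3-dioxolan-2-yl}-3-methylhex-2-enoyl]oxazolidin-2-one
Product: 20 (S)-4-benzyl-3-{[6-(tert-butyldimethylsilyloxy)-4,4-(ethylenedioxy)-15-noreudesm-6-en-9β-yl]carbonyl}oxazolidin-2-one (5αH,10βMe)
Conditions: Me2AlCl (1.6 equiv), CH2Cl2, −78 to −30 °C; pH 7 buffer quench
Reagents that add atoms: none
Why: Two-point binding of both imide carbonyls to aluminium holds the enoyl group planar and s-cis and makes C10 strongly electrophilic, and the 2-silyloxydiene then adds in a concerted, asynchronous [4+2] cycloaddition in which the donor terminus C5 bonds to C10 ahead of the C8–C9 bond; the closest known reaction type is the Lewis-acid-promoted intramolecular Diels–Alder reaction of trienyl N-acyl oxazolidinones of the 1,7,9-decatriene class. Ring B closes as the new cyclohexene assembled from the diene C5–C8 and the dienophile C9=C10, and ring A closes in the same event as the six-membered carbocycle spanned by the four-atom tether C1–C4 once C5–C10 forms. C10 is controlled by the auxiliary, whose benzyl group lies over one face of the bound E-enoyl unit so that the diene must approach the other face, which places C14 on the β side. C5 is controlled by the transition-state geometry, because with the acyl group endo and the tether exo the substituents C14 and C4 finish cis on ring B, which means 5α-H and a trans ring fusion, and C9 follows from the E dienophile geometry and is excised later. The step needs one dienophile face, the endo mode and one regiochemistry; the chelated auxiliary secures the first, overlap of the diene with the aluminium-bound carbonyl secures the second, and the tether secures the third in agreement with the polarity of the silyloxydiene. Me2AlCl is preferred over halide-richer Lewis acids because its Al–CH3 bonds destroy adventitious acid that would hydrolyse the silyl enol ether or open the ketal.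

Step 11
Reactants: 20 (S)-4-benzyl-3-{[6-(tert-butyldimethylsilyloxy)-4,4-(ethylenedioxy)-15-noreudesm-6-en-9β-yl]carbonyl}oxazolidin-2-one (5αH,10βMe)
Product: 21 6-(tert-butyldimethylsilyloxy)-4,4-(ethylenedioxy)-15-noreudesm-6-ene-9β-carboxylic acid (5αH,10βMe)
Conditions: LiOH, H2O2, THF/H2O, 0 °C; Na2SO3; 0.5 M HCl to pH 4, 0 °C
Reagents that add atoms: hydrogen peroxide, OO
Why: Hydroperoxide attacks the exocyclic imide carbonyl selectively even in hindered N-acyl oxazolidinones (peroxide-mediated auxiliary cleavage), which releases the C9 acid and the recoverable auxiliary while the hindered tetrasubstituted silyl enol ether should survive the cold basic medium.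

Step 12
Reactants: 21 6-(tert-butyldimethylsilyloxy)-4,4-(ethylenedioxy)-15-noreudesm-6-ene-9β-carboxylic acid (5αH,10βMe)
Product: 23 6-(tert-butyldimethylsilyloxy)-4,4-(ethylenedioxy)-15-noreudesm-6-ene (5αH,10βMe), via Barton ester 22 (not isolated)
Conditions: N-hydroxypyridine-2-thione, DCC, DMAP (cat.), CH2Cl2, rt, dark; then t-BuSH, hν (tungsten lamp), rt
Reagents that add atoms: none
Why: The thiohydroxamate ester fragments under visible light to CO2 and a secondary C9 radical that takes hydrogen from the thiol (Barton reductive decarboxylation), so the carbon that carried the auxiliary is excised without touching C10 or the enol ether.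

Step 13
Reactants: 23 6-(tert-butyldimethylsilyloxy)-4,4-(ethylenedioxy)-15-noreudesm-6-ene (5αH,10βMe)
Product: 24 4,4-(ethylenedioxy)-15-noreudesman-6-one (5αH,7αH,10βMe)
Conditions: Bu4NF, AcOH, THF, 0 °C to rt
Reagents that add atoms: none
Why: Fluoride cleaves the Si–O bond and the enol(ate) is protonated at C7 along the axial direction from the α face (buffered cleavage of a silyl enol ether), which gives the equatorial 7β-isopropyl group that is also the more stable epimer, while the acetic acid buffer keeps C5 from epimerising.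

Step 14
Reactants: 24 4,4-(ethylenedioxy)-15-noreudesman-6-one (5αH,7αH,10βMe)
Product: 25 4,4-(ethylenedioxy)-15-noreudesman-6β-ol (5αH,7αH,10βMe)
Conditions: LiBH(s-Bu)3, THF, −78 °C; H2O work-up
Reagents that add atoms: none
Why: The axial β trajectory to C6 is blocked by the C14 methyl and by the β oxygen of the ketal, so the bulky hydride attacks from the α side and gives the axial 6β alcohol (hindered-hydride ketone reduction).

Step 15
Reactants: 25 4,4-(ethylenedioxy)-15-noreudesman-6β-ol (5αH,7αH,10βMe)
Product: 26 6β-hydroxy-15-noreudesman-4-one (5αH,7αH,10βMe)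
Conditions: PPTS, acetone/H2O, 55 °C
Reagents that add atoms: water, O
Why: Mild acid-catalysed ketal hydrolysis frees the C4 ketone, helped by relief of the syn-axial contact between the ketal oxygen and C14, under conditions that should be too weak to dehydrate the β-hydroxy ketone.

Step 16
Reactants: 26 6β-hydroxy-15-noreudesman-4-one (5αH,7αH,10βMe)
Product: 27 eudesm-4(15)-en-6β-ol (5αH,7αH,10βMe)
Conditions: Zn, CH2Br2, TiCl4, THF (reagent pre-formed, excess); 26, CH2Cl2, 0 °C to rt
Reagents that add atoms: dibromomethane, BrCBr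
Why: The non-basic gem-dimetallic methylene reagent methylenates hindered, enolisable ketones without epimerising C5 or causing retro-aldol cleavage and tolerates the free hydroxyl (Takai–Lombardo methylenation), which introduces C15.

Step 17
Reactants: 27 eudesm-4(15)-en-6β-ol (5αH,7αH,10βMe); 28 2-(diethoxyphosphoryl)acetic acid
Product: 29 eudesm-4(15)-en-6β-yl 2-(diethoxyphosphoryl)acetate (5αH,7αH,10βMe)
Conditions: DCC, DMAP (cat.), CH2Cl2, 0 °C to rt
Reagents that add atoms: none
Why: While C4 is trigonal the axial 6β-hydroxyl has only one syn-axial neighbour (C14) and is acylated by the carbodiimide-activated acid (Steglich-type esterification), which installs an ester that is inert to osmylation and carries the latent cinnamate.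

Step 18
Reactants: 29 eudesm-4(15)-en-6β-yl 2-(diethoxyphosphoryl)acetate (5αH,7αH,10βMe)
Product: 30 4α,15-dihydroxyeudesman-6β-yl 2-(diethoxyphosphoryl)acetate (5αH,7αH,10βMe)
Conditions: OsO4 (cat.), N-methylmorpholine N-oxide, acetone/H2O, rt
Reagents that add atoms: osmium tetroxide (OsO4), O=[Os](=O)(=O)=O; N-methylmorpholine N-oxide, C[N+]1([O-])CCOCC1; water, O
Why: OsO4 adds to the exocyclic alkene from the α face because the β face is screened by the axial C14 methyl and the axial 6β ester (catalytic dihydroxylation with an N-oxide reoxidant), which sets C4 with the hydroxyl α and C15 β.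

Step 19
Reactants: 30 4α,15-dihydroxyeudesman-6β-yl 2-(diethoxyphosphoryl)acetate (5αH,7αH,10βMe); 31 benzaldehyde
Product: 32 4α,15-dihydroxyeudesman-6β-yl (E)-cinnamate (5αH,7αH,10βMe)
Conditions: LiCl, i-Pr2NEt, MeCN, rt
Reagents that add atoms: none
Why: The phosphonate anion generated by LiCl and amine olefinates benzaldehyde with high E selectivity under conditions mild enough for the free diol (Horner–Wadsworth–Emmons reaction under Masamune–Roush conditions), which completes the cinnamate and the target.

**Compound list**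

1 | 2-(3-chloropropyl)-1,3-dioxolane | ClCCCC1OCCO1 | starting material
2 | methyl but-2-ynoate | COC(=O)C#CC | starting material
3 | [3-(1,3-dioxolan-2-yl)propyl]magnesium chloride | Cl[Mg]CCCC1OCCO1 | intermediate
4 | [3-(1,3-dioxolan-2-yl)propyl]copper (as its magnesium halide complex) | [Cu]CCCC1OCCO1 | intermediate
5 | methyl (E)-6-(1,3-dioxolan-2-yl)-3-methylhex-2-enoate | COC(=O)/C=C(\C)CCCC1OCCO1 | intermediate
6 | methyl (E)-3-methyl-7-oxohept-2-enoate | COC(=O)/C=C(\C)CCCC=O | intermediate
7 | N-methoxy-N-methylacetamide | CC(=O)N(C)OC | starting material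
8 | lithium enolate of N-methoxy-N-methylacetamide | [Li]OC(=C)N(C)OC | intermediate
9 | methyl (E)-7-hydroxy-9-[methoxy(methyl)amino]-3-methyl-9-oxonon-2-enoate (racemic) | COC(=O)/C=C(\C)CCCC(O)CC(=O)N(C)OC | intermediate
10 | methyl (E)-9-[methoxy(methyl)amino]-3-methyl-7,9-dioxonon-2-enoate | COC(=O)/C=C(\C)CCCC(=O)CC(=O)N(C)OC | intermediate
11 | methyl (E)-6-[2-(2-{methoxy(methyl)amino}-2-oxoethyl)-1,3-dioxolan-2-yl]-3-methylhex-2-enoate | COC(=O)/C=C(\C)CCCC1(CC(=O)N(C)OC)OCCO1 | intermediate
12 | (E)-6-[2-(2-{methoxy(methyl)amino}-2-oxoethyl)-1,3-dioxolan-2-yl]-3-methylhex-2-enoic acid | OC(=O)/C=C(\C)CCCC1(CC(=O)N(C)OC)OCCO1 | intermediate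
13 | 2-bromo-3-methylbut-1-ene | C=C(Br)C(C)C | starting material
14 | (3-methylbut-1-en-2-yl)magnesium bromide | Br[Mg]C(=C)C(C)C | intermediate
15 | (E)-3-methyl-6-[2-(4-methyl-3-methylidene-2-oxopentyl)-1,3-dioxolan-2-yl]hex-2-enoic acid | OC(=O)/C=C(\C)CCCC1(CC(=O)C(=C)C(C)C)OCCO1 | intermediate
16 | (S)-4-benzyl-2-oxazolidinone | O=C1OC[C@H](Cc2ccccc2)N1 | starting material
17 | mixed anhydride of 15 with pivalic acid | CC(C)(C)C(=O)OC(=O)/C=C(\C)CCCC1(CC(=O)C(=C)C(C)C)OCCO1 | intermediate
18 | (S)-4-benzyl-3-{(E)-3-methyl-6-[2-(4-methyl-3-methylidene-2-oxopentyl)-1,3-dioxolan-2-yl]hex-2-enoyl}oxazolidin-2-one | O=C1OC[C@H](Cc2ccccc2)N1C(=O)/C=C(\C)CCCC3(OCCO3)CC(=O)C(=C)C(C)C | intermediate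
19 | (S)-4-benzyl-3-[(E)-6-{2-[(Z)-2-(tert-butyldimethylsilyloxy)-4-methyl-3-methylidenepent-1-en-1-yl]-1,3-dioxolan-2-yl}-3-methylhex-2-enoyl]oxazolidin-2-one (Diels–Alder precursor) | O=C1OC[C@H](Cc2ccccc2)N1C(=O)/C=C(\C)CCCC3(OCCO3)/C=C(O[Si](C)(C)C(C)(C)C)/C(=C)C(C)C | intermediate
20 | (S)-4-benzyl-3-{[6-(tert-butyldimethylsilyloxy)-4,4-(ethylenedioxy)-15-noreudesm-6-en-9β-yl]carbonyl}oxazolidin-2-one, 5α-H, 10β-CH3 (Diels–Alder product) | CC(C)C1=C(O[Si](C)(C)C(C)(C)C)[C@H]2C3(OCCO3)CCC[C@]2(C)[C@H](C1)C(=O)N4[C@@H](Cc5ccccc5)COC4=O | intermediate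
21 | 6-(tert-butyldimethylsilyloxy)-4,4-(ethylenedioxy)-15-noreudesm-6-ene-9β-carboxylic acid, 5α-H, 10β-CH3 | CC(C)C1=C(O[Si](C)(C)C(C)(C)C)[C@H]2C3(OCCO3)CCC[C@]2(C)[C@H](C1)C(=O)O | intermediate
22 | 2-thioxopyridin-1(2H)-yl ester of 21 (Barton ester) | CC(C)C1=C(O[Si](C)(C)C(C)(C)C)[C@H]2C3(OCCO3)CCC[C@]2(C)[C@H](C1)C(=O)ON4C=CC=CC4=S | intermediate
23 | 6-(tert-butyldimethylsilyloxy)-4,4-(ethylenedioxy)-15-noreudesm-6-ene, 5α-H, 10β-CH3 | CC(C)C1=C(O[Si](C)(C)C(C)(C)C)[C@H]2C3(OCCO3)CCC[C@]2(C)CC1 | intermediate
24 | 4,4-(ethylenedioxy)-15-noreudesman-6-one, 5α-H, 7α-H, 10β-CH3 | CC(C)[C@@H]1CC[C@@]2(C)CCCC3(OCCO3)[C@@H]2C1=O | intermediate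
25 | 4,4-(ethylenedioxy)-15-noreudesman-6β-ol, 5α-H, 7α-H, 10β-CH3 | CC(C)[C@@H]1CC[C@@]2(C)CCCC3(OCCO3)[C@@H]2[C@@H]1O | intermediate
26 | 6β-hydroxy-15-noreudesman-4-one, 5α-H, 7α-H, 10β-CH3 | CC(C)[C@@H]1CC[C@@]2(C)CCCC(=O)[C@@H]2[C@@H]1O | intermediate
27 | eudesm-4(15)-en-6β-ol, 5α-H, 7α-H, 10β-CH3 | CC(C)[C@@H]1CC[C@@]2(C)CCCC(=C)[C@@H]2[C@@H]1O | intermediate
28 | 2-(diethoxyphosphoryl)acetic acid | CCOP(=O)(CC(=O)O)OCC | starting material
29 | eudesm-4(15)-en-6β-yl 2-(diethoxyphosphoryl)acetate, 5α-H, 7α-H, 10β-CH3 | CC(C)[C@@H]1CC[C@@]2(C)CCCC(=C)[C@@H]2[C@@H]1OC(=O)CP(=O)(OCC)OCC | intermediate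
30 | 4α,15-dihydroxyeudesman-6β-yl 2-(diethoxyphosphoryl)acetate, 5α-H, 7α-H, 10β-CH3 | CC(C)[C@@H]1CC[C@@]2(C)CCC[C@](O)(CO)[C@@H]2[C@@H]1OC(=O)CP(=O)(OCC)OCC | intermediate
31 | benzaldehyde | O=Cc1ccccc1 | starting material
32 | 4α,15-dihydroxyeudesman-6β-yl (E)-cinnamate, 5α-H, 7α-H, 10β-CH3 (CNP0198850.1) | CC(C)[C@@H]1CC[C@@]2(C)CCC[C@](O)(CO)[C@@H]2[C@@H]1OC(=O)/C=C/c1ccccc1 | target

**Totals and risks**

Total step count: 19. Longest linear sequence: 19 steps (1 to 32); all other inputs enter as purchased reagents.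

Steps most likely to fail:

Step 10. The stoichiometric aluminium Lewis acid may ionise the C4 ketal, which is allylic to the electron-rich dienol ether, or strip the silyl group, and the sluggish β,β-disubstituted dienophile may lose endo and facial control. The fallback replaces auxiliary control by catalyst control with a chelating copper complex used in catalytic amount. It sets out from 15: the mixed anhydride 17 is made as in step 8 and acylates oxazolidin-2-one (LiCl, Et3N) to give the achiral imide 3-{(E)-3-methyl-6-[2-(4-methyl-3-methylidene-2-oxopentyl)-1,3-dioxolan-2-yl]hex-2-enoyl}oxazolidin-2-one F1. TBSOTf/Et3N converts it into the Z silyl dienol ether F2. A bis(oxazoline) complex of divalent copper, [Cu(t-Bu-box)](SbF6)2 (5–10 mol %, CH2Cl2, −20 °C to rt; t-Bu-box = 2,2′-isopropylidenebis(4-tert-butyl-2-oxazoline), the ligand enantiomer being chosen so that the square-planar chelate exposes the same enoyl face), then promotes the same intramolecular Diels–Alder reaction, a known mode of catalysis for trienyl N-acyl oxazolidinones, to give the oxazolidinone cycloadduct F3. LiOH/H2O2 cleaves F3 to the acid 21, where the route is rejoined.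

Step 9. The silylation may also deprotonate and silylate the γ-position of the enoyl imide, the silyl triflate may open the ketal, and the dienol ether may hydrolyse during isolation. The fallback makes the diene before the imide exists. It sets out from 15: TBSOTf (2.5 equiv)/Et3N silylates both the acid and the ketone to give the silyl ester silyl dienol ether F4. Cold aqueous K2CO3 in THF cleaves only the labile silyl ester and gives the dienol ether acid F5, kept as its triethylammonium salt. t-BuCOCl/Et3N gives the mixed pivalic anhydride F6, and 16 with LiCl then gives 19, where the route is rejoined.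

Step 15. The free β-hydroxy ketone may dehydrate across C5–C6 under acid, since H5 and the 6β-hydroxyl are trans-diaxial, or open by retro-aldol cleavage in the methylenation that follows. The fallback protects the hydroxyl first. It sets out from 25: TBSOTf/2,6-lutidine gives the 6β-silyl ether ketal F7. PPTS in wet acetone gives the 6β-silyloxy ketone F8. Zn/CH2Br2/TiCl4 gives the 6β-silyloxy alkene F9. Bu4NF in THF at 50 °C returns 27, where the route is rejoined.

Further compounds

F1 | step 10 | 3-{(E)-3-methyl-6-[2-(4-methyl-3-methylidene-2-oxopentyl)-1,3-dioxolan-2-yl]hex-2-enoyl}oxazolidin-2-one | O=C1OCCN1C(=O)/C=C(\C)CCCC2(OCCO2)CC(=O)C(=C)C(C)C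
F2 | step 10 | (Z)-tert-butyldimethylsilyl dienol ether of F1 | O=C1OCCN1C(=O)/C=C(\C)CCCC2(OCCO2)/C=C(O[Si](C)(C)C(C)(C)C)/C(=C)C(C)C
F3 | step 10 | 3-{[6-(tert-butyldimethylsilyloxy)-4,4-(ethylenedioxy)-15-noreudesm-6-en-9β-yl]carbonyl}oxazolidin-2-one, 5α-H, 10β-CH3 | CC(C)C1=C(O[Si](C)(C)C(C)(C)C)[C@H]2C3(OCCO3)CCC[C@]2(C)[C@H](C1)C(=O)N4CCOC4=O
F4 | step 9 | tert-butyldimethylsilyl ester of the (Z)-tert-butyldimethylsilyl dienol ether of 15 | CC(C)(C)[Si](C)(C)OC(=O)/C=C(\C)CCCC1(OCCO1)/C=C(O[Si](C)(C)C(C)(C)C)/C(=C)C(C)C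
F5 | step 9 | (E)-6-{2-[(Z)-2-(tert-butyldimethylsilyloxy)-4-methyl-3-methylidenepent-1-en-1-yl]-1,3-dioxolan-2-yl}-3-methylhex-2-enoic acid | OC(=O)/C=C(\C)CCCC1(OCCO1)/C=C(O[Si](C)(C)C(C)(C)C)/C(=C)C(C)C
F6 | step 9 | mixed anhydride of F5 with pivalic acid | CC(C)(C)C(=O)OC(=O)/C=C(\C)CCCC1(OCCO1)/C=C(O[Si](C)(C)C(C)(C)C)/C(=C)C(C)C
F7 | step 15 | 6β-(tert-butyldimethylsilyloxy)-4,4-(ethylenedioxy)-15-noreudesmane, 5α-H, 7α-H, 10β-CH3 | CC(C)[C@@H]1CC[C@@]2(C)CCCC3(OCCO3)[C@@H]2[C@@H]1O[Si](C)(C)C(C)(C)C
F8 | step 15 | 6β-(tert-butyldimethylsilyloxy)-15-noreudesman-4-one, 5α-H, 7α-H, 10β-CH3 | CC(C)[C@@H]1CC[C@@]2(C)CCCC(=O)[C@@H]2[C@@H]1O[Si](C)(C)C(C)(C)C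
F9 | step 15 | 6β-(tert-butyldimethylsilyloxy)eudesm-4(15)-ene, 5α-H, 7α-H, 10β-CH3 | CC(C)[C@@H]1CC[C@@]2(C)CCCC(=C)[C@@H]2[C@@H]1O[Si](C)(C)C(C)(C)C
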